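The rate constants are made up; what happens was integrated by code.

**Two partners.** If Uj meets Ux and dissolved Xo together, it is lost by two pseudo-first-order steps at once, so the share of UxUj should follow from the concentrations of the two.

    Ve → Uj (k1 = 0.702 s⁻¹, Ea1 = 84.0 kJ mol⁻¹)
    Ux + Uj → UxUj (k2 = 6490 L mol⁻¹ s⁻¹, Ea2 = 46.0 kJ mol⁻¹)
    Xo + Uj → XoUj (k3 = 1.70 × 10⁵ L mol⁻¹ s⁻¹, Ea3 = 34.0 kJ mol⁻¹)
    UxUj → Kj (k4 = 3.59 × 10⁻⁴ s⁻¹, Ea4 = 95.0 kJ mol⁻¹)
    UxUj ⇌ Jy (K5 = 0.11, k5 = 0.334 s⁻¹, Ea5 = 88.0 kJ mol⁻¹, ΔH5 = −8.00 kJ mol⁻¹)
    Ji ⇌ Xo, rate k6*(csat - [Xo]) (k6 = 3.14 s⁻¹, csat = 0.18 mM)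
    (constants at 70 °C)

| setting | gamma | epsilon | theta | eta | delta | beta |
|---|---|---|---|---|---|---|
| Ve | 0.50 mM | 0.50 mM | 0.50 mM | 0.50 mM (fed, over 10 s) | 0.50 mM | 0.50 mM |
| Ux | 5.00 equiv (fed, over 10 s) | 5.00 equiv | 5.00 equiv | 5.00 equiv | 5.00 equiv (fed, over 10 s) | 5.00 equiv (fed, over 2.5 s) |
| Ji | 0.18 mM (held) | 0.18 mM (held) | 0.18 mM (held) | 0.18 mM (held) | 0.18 mM (held) | 0.18 mM (held) |
| time | 15 s | 15 s | 15 s | 15 s | 15 s | 15 s |
| remark | the addition at 50 °C, then warmed to 70 °C; the feed brings no volume worth counting | everything together at the start at 50 °C, warmed to 70 °C at 10 s | everything together at the start | all else is in the flask from the start; the feed brings no volume worth counting | all else is in the flask from the start; the feed brings no volume worth counting | all else is in the flask from the start; the feed brings no volume worth counting |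
| temperature |  |  | 70 °C | 70 °C | 70 °C | 70 °C |

- at the start none of Xo is dissolved
- all constants are for 70 °C and move with temperature by the activation energies and enthalpies

- the flask with the highest share of UxUj in UxUj plus XoUj ("all alike" if they lie within 1.5 percentage points) (gamma / epsilon / theta / eta / delta / beta / all alike)
- share of UxUj in UxUj plus XoUj at the end, gamma
- share of UxUj in UxUj plus XoUj at the end, epsilon
- share of UxUj in UxUj plus XoUj at the end, theta
- share of UxUj in UxUj plus XoUj at the end, eta
- share of UxUj in UxUj plus XoUj at the end, delta
- share of UxUj in UxUj plus XoUj at the end, beta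

**Balance level.** With Ux held at its charged 2.50 mM, the balance level of Xo is 0.0954 mM: the dissolved Xo at which Ux and Xo take Uj at equal rates, found as the rate constant of the Ux step times Ux, over the rate constant of the Xo step. UxUj also shares itself with Jy at the ratio K5, and in delta the relaxation half-life of 0.206 s is short against 15 s. The share of UxUj at the end is therefore reckoned as the balance level over the balance level plus 1.11 times Xo.

**First way.** Hold Xo at saturation in theta and work in powers of ten. The Xo constant exceeds the Ux constant by 1.42 powers, while Ux exceeds saturated Xo by 1.14 powers. The Xo branch therefore leads by 0.276 powers, and the share comes to 32.3 %.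

**Second way.** Xo has to cross from the gas, since the flask opens with none dissolved and the charge of Ve exceeds saturation. Transfer must match uptake. In theta, averaged over the Ve consumed, Uj forms at half the opening rate of Ve, and over the transfer coefficient this is a draw of 0.0559 mM. The deficit below saturation, times Xo plus the balance level, equals the draw times Xo. This quadratic gives Xo as 0.146 mM and a share of 37.0 %.

**Which cheats.** The ways part, and the first cheats in theta, because it places Xo at 0.18 mM while the transfer balance reckons it lower during the uptake. The second omits the dissolving lag of 0.318 s, shorter than the Ve lifetime of 1.42 s. Since that lag lowers early Xo, theta should lie somewhat above this figure.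

**Slow feeds.** In eta the steady feed draws 0.0159 mM, so Xo is reckoned at 0.170 mM and the share at 33.6 %, against 32.3 % from the first way. In delta, with Ve charged at the start, Uj forms on average one Ve lifetime after the start, and the dosing time is 7.0 such lifetimes. At that moment Ux has reached one part in 7.0 of its charge, so the balance level is reckoned as 0.0136 mM. The same draw as theta gives Xo as 0.129 mM and a share of 8.65 %. The order reckoned is theta above eta above delta; gamma, epsilon and beta are not reckoned here.

**The result.** The forecast names theta, with gamma 18.5 %, epsilon 29 %, theta 39 %, eta 32 %, delta 7.5 % and beta 21 %, on the ground that “Uj is a short-lived intermediate split between Ux and dissolved Xo”. The simulation gives gamma 19.2 %, epsilon 29.8 %, theta 40.8 %, eta 32.7 %, delta 8.09 % and beta 22.3 %, so theta stands highest.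

**The neighbour.** A neighbour of delta takes 2.0 mM of Ve with its equivalents held, which multiplies both the balance level and the draw by 4.00. The level becomes 0.0544 mM and the draw 0.224 mM. The quadratic then gives Xo as 0.0614 mM and a share of 44.4 %, whereas saturated Xo gives 21.4 %. At 15.0 s that neighbour holds UxUj at 39.1 % and XoUj at 56.4 % of the Ve charged, a share of 41.0 %.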